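The ring atoms are labelled C1 (bears the side chain), C2 (bears the ester oxygen), C3 (C=O), C4 (bears CH3), C5 (oxirane CH) and C6 (CH2); C7 is the side-chain oxirane carbon. The carbocycle is cut into two three-carbon halves: the ketone with its two nucleophilic α-carbons (C2–C3–C4, as allyl 3-oxopentanoate) and an enal (C5–C6–C1) that already carries C7. One amine-catalysed Michael/aldol-condensation domino forms C1–C2 and C4–C5, closes the ring as a carvone-type enone and sets C1 by catalyst control. It exploits the 1,3-relationship of C2 and C4 across the C3 carbonyl and the 1,5-relationship of C3 and C5. Hydroxyl-directed epoxidation, C2 acyloxylation and a singlet-oxygen ene reaction finish the target.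

Key step: step 9

Remark: further labels are C8 (side-chain carbonyl carbon), C9, C10 and C11 (carbon bearing OOH). The C8 carbinol made in step 4 is carried as both epimers, which converge in step 17. "Cis" and "trans" refer to the C1 side chain.

Step 1
Reactants: 1 2-methylidenepropane-1,3-diol
Product: 2 2-{[(4-methoxybenzyl)oxy]methyl}prop-2-en-1-ol
Conditions: NaH (1 equiv), 4-methoxybenzyl chloride (1 equiv), Bu4NI (cat.), THF–DMF, 0 °C → rt
Reagents that add atoms: 4-methoxybenzyl chloride COc1ccc(CCl)cc1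
Why: Williamson etherification of the symmetric diol with one equivalent of base should give the mono-ether, with unreacted diol recovered.

Step 2
Reactants: 2 2-{[(4-methoxybenzyl)oxy]methyl}prop-2-en-1-ol
Product: 3 (S)-(2-{[(4-methoxybenzyl)oxy]methyl}oxiran-2-yl)methanol
Conditions: Ti(OiPr)4 (10 mol%), L-(+)-diethyl tartrate (12 mol%), tBuOOH (decane), 4 Å molecular sieves, CH2Cl2, −20 °C
Reagents that add atoms: tert-butyl hydroperoxide CC(C)(C)OO
Why: Sharpless asymmetric epoxidation of a 2-substituted allylic alcohol, in which the L-(+)-tartrate complex delivers oxygen to the same face as in the epoxidation of (E)-hex-2-en-1-ol to its (2S,3S)-epoxide, should set C7 with the free CH2OH arm destined for C8 and the ether arm for C1.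

Step 3
Reactants: 3 (S)-(2-{[(4-methoxybenzyl)oxy]methyl}oxiran-2-yl)methanol
Product: 4 (S)-2-{[(4-methoxybenzyl)oxy]methyl}oxirane-2-carbaldehyde
Conditions: Dess–Martin periodinane, pyridine, CH2Cl2, 0 °C → rt
Reagents that add atoms: none
Why: Dess–Martin oxidation of the primary alcohol under buffered conditions should give the aldehyde, whose fully substituted α-carbon (C7) cannot epimerise.

Step 4
Reactants: 4 (S)-2-{[(4-methoxybenzyl)oxy]methyl}oxirane-2-carbaldehyde; 5 1-chloro-3-methylbut-2-ene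
Product: 7 1-[(2S)-2-{[(4-methoxybenzyl)oxy]methyl}oxiran-2-yl]-4-methylpent-3-en-1-ol (both C8 epimers), via prenylbarium chloride 6 (not isolated)
Conditions: BaI2, Li, biphenyl, THF, rt; then 5, −78 °C; then 4, −78 °C; aq. NH4Cl
Reagents that add atoms: none
Why: Carbonyl allylation with an allylic barium reagent, which reacts at its unsubstituted α-terminus, should give the linear C8–C9–C10=C11 chain; the C8 carbinol centre is not controlled and is oxidised to the ketone in step 17.

Step 5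
Reactants: 7 1-[(2S)-2-{[(4-methoxybenzyl)oxy]methyl}oxiran-2-yl]-4-methylpent-3-en-1-ol
Product: 8 triethyl({1-[(2S)-2-{[(4-methoxybenzyl)oxy]methyl}oxiran-2-yl]-4-methylpent-3-en-1-yl}oxy)silane
Conditions: Et3SiCl, imidazole, DMAP (cat.), CH2Cl2, 0 °C → rt
Reagents that add atoms: chlorotriethylsilane CC[Si](Cl)(CC)CC
Why: Silylation of the secondary alcohol masks the C8 oxygen, which keeps it from lactol formation in step 9 and from directing epoxidation in step 12.

Step 6
Reactants: 8 triethyl({1-[(2S)-2-{[(4-methoxybenzyl)oxy]methyl}oxiran-2-yl]-4-methylpent-3-en-1-yl}oxy)silane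
Product: 9 [(2R)-2-{4-methyl-1-[(triethylsilyl)oxy]pent-3-en-1-yl}oxiran-2-yl]methanol
Conditions: DDQ, CH2Cl2–pH 7 buffer, 0 °C
Reagents that add atoms: none
Why: Oxidative cleavage of the 4-methoxybenzyl ether by DDQ should leave the silyl ether, the oxirane and the trisubstituted alkene untouched.

Step 7
Reactants: 9 [(2R)-2-{4-methyl-1-[(triethylsilyl)oxy]pent-3-en-1-yl}oxiran-2-yl]methanol; 10 2-(triphenylphosphoranylidene)acetaldehyde
Product: 12 (2E)-3-[(2R)-2-{4-methyl-1-[(triethylsilyl)oxy]pent-3-en-1-yl}oxiran-2-yl]prop-2-enal, via oxirane-2-carbaldehyde 11 (not isolated)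
Conditions: Dess–Martin periodinane, pyridine, CH2Cl2, 0 °C → rt; then 10, 40 °C, same flask
Reagents that add atoms: none
Why: Dess–Martin oxidation followed in the same flask by Wittig olefination with the stabilised formyl ylide should give the (E)-enal (C1=C6–C5) from the non-enolisable aldehyde.

Step 8
Reactants: 13 methyl 3-oxopentanoate; 14 prop-2-en-1-ol
Product: 15 prop-2-en-1-yl 3-oxopentanoate
Conditions: DMAP (cat.), toluene, reflux, 4 Å molecular sieves (removal of MeOH)
Reagents that add atoms: none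
Why: Transesterification of a β-keto ester, driven by removal of methanol, installs an ester that can later be removed under neutral conditions.

Step 9
Reactants: 12 (2E)-3-[(2R)-2-{4-methyl-1-[(triethylsilyl)oxy]pent-3-en-1-yl}oxiran-2-yl]prop-2-enal; 15 prop-2-en-1-yl 3-oxopentanoate
Product: 18 prop-2-en-1-yl 3-methyl-2-oxo-6-[(2R)-2-{4-methyl-1-[(triethylsilyl)oxy]pent-3-en-1-yl}oxiran-2-yl]cyclohex-3-ene-1-carboxylate (C1 as in the target), via Michael adduct 16 (not isolated), via aldol 17 (not isolated)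
Conditions: (S)-2-{bis[3,5-bis(trifluoromethyl)phenyl][(trimethylsilyl)oxy]methyl}pyrrolidine (20 mol%), PhCO2H (20 mol%), toluene, 0 °C → rt, then 40 °C
Reagents that add atoms: none
Why: The catalyst condenses with enal 12 to an E,s-trans iminium ion, and the C2 enol of β-keto ester 15 adds to C1 on the face opposite the diaryl(silyloxy)methyl group, which forms C1–C2 and should fix C1 in the configuration of the target. The resulting enamine is protonated, and the ethyl-ketone enol (C3=C4) then attacks C5 of the aldehyde (or its iminium ion) in a 6-(enolendo)-exo-trig aldol/Mannich closure that forms C4–C5; loss of water (or of the amine) gives the conjugated enone. The closest known reaction type is the secondary-amine-catalysed Michael/aldol condensation of β-keto esters with enals to cyclohexenones, a Robinson-type [3+3] annulation. Only C1 needs control: C2 is epimerisable and is erased in step 10, and C7 comes from step 2, with the catalyst expected to override its 1,2-induction. Chemoselectivity rests on the substrate: C7 is fully substituted, so neither a dienamine nor conjugate opening of the vinyl oxirane is available, and closure through C2 would give a four-membered ring, so only C4 can reach C5.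

Step 10
Reactants: 18 prop-2-en-1-yl 3-methyl-2-oxo-6-[(2R)-2-{4-methyl-1-[(triethylsilyl)oxy]pent-3-en-1-yl}oxiran-2-yl]cyclohex-3-ene-1-carboxylate
Product: 20 (5R)-2-methyl-5-[(2R)-2-{4-methyl-1-[(triethylsilyl)oxy]pent-3-en-1-yl}oxiran-2-yl]cyclohex-2-en-1-one, via β-keto acid 19 (not isolated)
Conditions: Pd(OAc)2 (5 mol%), PPh3 (20 mol%), HCO2H, Et3N, THF, rt
Reagents that add atoms: none
Why: In this Tsuji-type deallylation zerovalent palladium ionises the allyl ester, formate reduces the π-allyl complex to propene and the β-keto acid loses CO2, which should leave the carvone-type enone with C1 untouched.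

Step 11
Reactants: 20 (5R)-2-methyl-5-[(2R)-2-{4-methyl-1-[(triethylsilyl)oxy]pent-3-en-1-yl}oxiran-2-yl]cyclohex-2-en-1-one
Product: 21 (1R,5R)-2-methyl-5-[(2R)-2-{4-methyl-1-[(triethylsilyl)oxy]pent-3-en-1-yl}oxiran-2-yl]cyclohex-2-en-1-ol (C3 hydroxyl cis to the side chain)
Conditions: NaBH4, CeCl3·7H2O, MeOH, −78 °C
Reagents that add atoms: none
Why: Luche 1,2-reduction with axial hydride delivery should give the pseudo-equatorial C3 alcohol cis to the C1 side chain, as carvone gives cis-carveol.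

Step 12
Reactants: 21 (1R,5R)-2-methyl-5-[(2R)-2-{4-methyl-1-[(triethylsilyl)oxy]pent-3-en-1-yl}oxiran-2-yl]cyclohex-2-en-1-ol
Product: 22 1-methyl-4-[(2R)-2-{4-methyl-1-[(triethylsilyl)oxy]pent-3-en-1-yl}oxiran-2-yl]-7-oxabicyclo[4.1.0]heptan-2-ol (hydroxyl, ring oxirane and side chain all cis)
Conditions: VO(acac)2 (5 mol%), tBuOOH (decane), CH2Cl2, 0 °C → rt
Reagents that add atoms: tert-butyl hydroperoxide CC(C)(C)OO
Why: In this hydroxyl-directed epoxidation the vanadium alkoxide of C3–OH delivers oxygen to the syn face of C4=C5, which should place the oxirane cis to the C1 side chain, while the remote C10=C11 alkene has no free directing hydroxyl.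

Step 13
Reactants: 22 1-methyl-4-[(2R)-2-{4-methyl-1-[(triethylsilyl)oxy]pent-3-en-1-yl}oxiran-2-yl]-7-oxabicyclo[4.1.0]heptan-2-ol
Product: 23 (1S,4R,6S)-1-methyl-4-[(2R)-2-{4-methyl-1-[(triethylsilyl)oxy]pent-3-en-1-yl}oxiran-2-yl]-7-oxabicyclo[4.1.0]heptan-2-one
Conditions: Dess–Martin periodinane, pyridine, CH2Cl2, 0 °C → rt
Reagents that add atoms: none
Why: Dess–Martin oxidation should return the C3 ketone without touching either oxirane, giving the epoxy ketone with the oxirane cis to the side chain.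

Step 14
Reactants: 23 (1S,4R,6S)-1-methyl-4-[(2R)-2-{4-methyl-1-[(triethylsilyl)oxy]pent-3-en-1-yl}oxiran-2-yl]-7-oxabicyclo[4.1.0]heptan-2-one
Product: 24 (1S,3S,4R,6S)-3-hydroxy-1-methyl-4-[(2R)-2-{4-methyl-1-[(triethylsilyl)oxy]pent-3-en-1-yl}oxiran-2-yl]-7-oxabicyclo[4.1.0]heptan-2-one (C2 hydroxyl trans to the side chain)
Conditions: KN(SiMe3)2, THF, −78 °C; then 2-(benzenesulfonyl)-3-phenyloxaziridine, −78 °C; aq. NH4Cl
Reagents that add atoms: 2-(benzenesulfonyl)-3-phenyloxaziridine O=S(=O)(N1OC1c1ccccc1)c1ccccc1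
Why: In this enolate oxidation with an N-sulfonyloxaziridine C2 is the only enolisable position (C4 is fully substituted), and oxygen should be delivered anti to the adjacent C1 side chain to give the trans C1/C2 relationship.

Step 15
Reactants: 24 (1S,3S,4R,6S)-3-hydroxy-1-methyl-4-[(2R)-2-{4-methyl-1-[(triethylsilyl)oxy]pent-3-en-1-yl}oxiran-2-yl]-7-oxabicyclo[4.1.0]heptan-2-one; 25 3-methylbutanoyl chloride
Product: 26 (1S,3S,4R,6S)-1-methyl-4-[(2R)-2-{4-methyl-1-[(triethylsilyl)oxy]pent-3-en-1-yl}oxiran-2-yl]-2-oxo-7-oxabicyclo[4.1.0]heptan-3-yl 3-methylbutanoate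
Conditions: pyridine, DMAP (cat.), CH2Cl2, 0 °C
Reagents that add atoms: none
Why: DMAP-catalysed acylation of the secondary α-hydroxy ketone should install the 3-methylbutanoate with retention at C2.

Step 16
Reactants: 26 (1S,3S,4R,6S)-1-methyl-4-[(2R)-2-{4-methyl-1-[(triethylsilyl)oxy]pent-3-en-1-yl}oxiran-2-yl]-2-oxo-7-oxabicyclo[4.1.0]heptan-3-yl 3-methylbutanoate
Product: 27 (1S,3S,4R,6S)-4-[(2R)-2-(1-hydroxy-4-methylpent-3-en-1-yl)oxiran-2-yl]-1-methyl-2-oxo-7-oxabicyclo[4.1.0]heptan-3-yl 3-methylbutanoate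
Conditions: HF·pyridine, pyridine, THF, 0 °C
Reagents that add atoms: none
Why: Pyridine-buffered fluoride cleavage of the triethylsilyl ether should free the C8 hydroxyl while the ester and both oxiranes survive.

Step 17
Reactants: 27 (1S,3S,4R,6S)-4-[(2R)-2-(1-hydroxy-4-methylpent-3-en-1-yl)oxiran-2-yl]-1-methyl-2-oxo-7-oxabicyclo[4.1.0]heptan-3-yl 3-methylbutanoate
Product: 28 (1S,3S,4R,6S)-1-methyl-4-[(2R)-2-(4-methylpent-3-enoyl)oxiran-2-yl]-2-oxo-7-oxabicyclo[4.1.0]heptan-3-yl 3-methylbutanoate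
Conditions: Dess–Martin periodinane, pyridine, CH2Cl2, 0 °C → rt
Reagents that add atoms: none
Why: Dess–Martin oxidation should converge both C8 epimers on the β,γ-unsaturated ketone, the buffered non-basic medium keeping the C10=C11 double bond out of conjugation.

Step 18
Reactants: 28 (1S,3S,4R,6S)-1-methyl-4-[(2R)-2-(4-methylpent-3-enoyl)oxiran-2-yl]-2-oxo-7-oxabicyclo[4.1.0]heptan-3-yl 3-methylbutanoate
Product: 29 (1S,3S,4R,6S)-4-{(2R)-2-[(2E)-4-hydroperoxy-4-methylpent-2-enoyl]oxiran-2-yl}-1-methyl-2-oxo-7-oxabicyclo[4.1.0]heptan-3-yl 3-methylbutanoate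
Conditions: O2, tetraphenylporphyrin (cat.), visible light, CH2Cl2, −20 °C
Reagents that add atoms: dioxygen (as singlet oxygen) O=O
Why: In this Schenck ene reaction of singlet oxygen with the only alkene, abstraction of a C9 hydrogen (allylic, α to the C8 carbonyl and on the more substituted side of the alkene) should move the double bond into conjugation as the (E)-enone and place the hydroperoxide on the tertiary C11.

Compound list
1 | 2-methylidenepropane-1,3-diol | C=C(CO)CO | starting material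
2 | 2-{[(4-methoxybenzyl)oxy]methyl}prop-2-en-1-ol | C=C(CO)COCc1ccc(OC)cc1 | intermediate
3 | (S)-(2-{[(4-methoxybenzyl)oxy]methyl}oxiran-2-yl)methanol | COc1ccc(COC[C@]2(CO)CO2)cc1 | intermediate
4 | (S)-2-{[(4-methoxybenzyl)oxy]methyl}oxirane-2-carbaldehyde | COc1ccc(COC[C@]2(C=O)CO2)cc1 | intermediate
5 | 1-chloro-3-methylbut-2-ene | CC(C)=CCCl | starting material
6 | (3-methylbut-2-en-1-yl)barium chloride (prenylbarium chloride) | CC(C)=CC[Ba]Cl | intermediate
7 | 1-[(2S)-2-{[(4-methoxybenzyl)oxy]methyl}oxiran-2-yl]-4-methylpent-3-en-1-ol (both C8 epimers) | COc1ccc(COC[C@]2(C(O)CC=C(C)C)CO2)cc1 | intermediate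
8 | triethyl({1-[(2S)-2-{[(4-methoxybenzyl)oxy]methyl}oxiran-2-yl]-4-methylpent-3-en-1-yl}oxy)silane | COc1ccc(COC[C@]2(C(O[Si](CC)(CC)CC)CC=C(C)C)CO2)cc1 | intermediate
9 | [(2R)-2-{4-methyl-1-[(triethylsilyl)oxy]pent-3-en-1-yl}oxiran-2-yl]methanol | OC[C@]1(C(O[Si](CC)(CC)CC)CC=C(C)C)CO1 | intermediate
10 | 2-(triphenylphosphoranylidene)acetaldehyde | O=CC=P(c1ccccc1)(c1ccccc1)c1ccccc1 | starting material
11 | (2R)-2-{4-methyl-1-[(triethylsilyl)oxy]pent-3-en-1-yl}oxirane-2-carbaldehyde | O=C[C@]1(C(O[Si](CC)(CC)CC)CC=C(C)C)CO1 | intermediate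
12 | (2E)-3-[(2R)-2-{4-methyl-1-[(triethylsilyl)oxy]pent-3-en-1-yl}oxiran-2-yl]prop-2-enal | O=C/C=C/[C@]1(C(O[Si](CC)(CC)CC)CC=C(C)C)CO1 | intermediate
13 | methyl 3-oxopentanoate | CCC(=O)CC(=O)OC | starting material
14 | prop-2-en-1-ol | C=CCO | starting material
15 | prop-2-en-1-yl 3-oxopentanoate | CCC(=O)CC(=O)OCC=C | intermediate
16 | prop-2-en-1-yl 3-oxo-2-{3-oxo-1-[(2R)-2-{4-methyl-1-[(triethylsilyl)oxy]pent-3-en-1-yl}oxiran-2-yl]propyl}pentanoate (Michael adduct; C1 as in the target, C2 unfixed) | O=CC[C@H](C(C(=O)OCC=C)C(=O)CC)[C@]1(C(O[Si](CC)(CC)CC)CC=C(C)C)CO1 | intermediate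
17 | prop-2-en-1-yl 4-hydroxy-3-methyl-2-oxo-6-[(2R)-2-{4-methyl-1-[(triethylsilyl)oxy]pent-3-en-1-yl}oxiran-2-yl]cyclohexane-1-carboxylate (aldol; C2, C4, C5 unfixed) | C=CCOC(=O)C1C(=O)C(C)C(O)C[C@H]1[C@]1(C(O[Si](CC)(CC)CC)CC=C(C)C)CO1 | intermediate
18 | prop-2-en-1-yl 3-methyl-2-oxo-6-[(2R)-2-{4-methyl-1-[(triethylsilyl)oxy]pent-3-en-1-yl}oxiran-2-yl]cyclohex-3-ene-1-carboxylate (C1 as in the target, C2 unfixed) | C=CCOC(=O)C1C(=O)C(C)=CC[C@H]1[C@]1(C(O[Si](CC)(CC)CC)CC=C(C)C)CO1 | intermediate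
19 | 3-methyl-2-oxo-6-[(2R)-2-{4-methyl-1-[(triethylsilyl)oxy]pent-3-en-1-yl}oxiran-2-yl]cyclohex-3-ene-1-carboxylic acid (β-keto acid) | OC(=O)C1C(=O)C(C)=CC[C@H]1[C@]1(C(O[Si](CC)(CC)CC)CC=C(C)C)CO1 | intermediate
20 | (5R)-2-methyl-5-[(2R)-2-{4-methyl-1-[(triethylsilyl)oxy]pent-3-en-1-yl}oxiran-2-yl]cyclohex-2-en-1-one | C1C(=O)C(C)=CC[C@H]1[C@]1(C(O[Si](CC)(CC)CC)CC=C(C)C)CO1 | intermediate
21 | (1R,5R)-2-methyl-5-[(2R)-2-{4-methyl-1-[(triethylsilyl)oxy]pent-3-en-1-yl}oxiran-2-yl]cyclohex-2-en-1-ol | C1[C@@H](O)C(C)=CC[C@H]1[C@]1(C(O[Si](CC)(CC)CC)CC=C(C)C)CO1 | intermediate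
22 | 1-methyl-4-[(2R)-2-{4-methyl-1-[(triethylsilyl)oxy]pent-3-en-1-yl}oxiran-2-yl]-7-oxabicyclo[4.1.0]heptan-2-ol (hydroxyl, ring oxirane and side chain all cis) | C1[C@@H](O)[C@@]2(C)O[C@H]2C[C@H]1[C@]1(C(O[Si](CC)(CC)CC)CC=C(C)C)CO1 | intermediate
23 | (1S,4R,6S)-1-methyl-4-[(2R)-2-{4-methyl-1-[(triethylsilyl)oxy]pent-3-en-1-yl}oxiran-2-yl]-7-oxabicyclo[4.1.0]heptan-2-one | C1C(=O)[C@@]2(C)O[C@H]2C[C@H]1[C@]1(C(O[Si](CC)(CC)CC)CC=C(C)C)CO1 | intermediate
24 | (1S,3S,4R,6S)-3-hydroxy-1-methyl-4-[(2R)-2-{4-methyl-1-[(triethylsilyl)oxy]pent-3-en-1-yl}oxiran-2-yl]-7-oxabicyclo[4.1.0]heptan-2-one | O[C@@H]1C(=O)[C@@]2(C)O[C@H]2C[C@H]1[C@]1(C(O[Si](CC)(CC)CC)CC=C(C)C)CO1 | intermediate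
25 | 3-methylbutanoyl chloride | CC(C)CC(=O)Cl | starting material
26 | (1S,3S,4R,6S)-1-methyl-4-[(2R)-2-{4-methyl-1-[(triethylsilyl)oxy]pent-3-en-1-yl}oxiran-2-yl]-2-oxo-7-oxabicyclo[4.1.0]heptan-3-yl 3-methylbutanoate | CC(C)CC(=O)O[C@@H]1C(=O)[C@@]2(C)O[C@H]2C[C@H]1[C@]1(C(O[Si](CC)(CC)CC)CC=C(C)C)CO1 | intermediate
27 | (1S,3S,4R,6S)-4-[(2R)-2-(1-hydroxy-4-methylpent-3-en-1-yl)oxiran-2-yl]-1-methyl-2-oxo-7-oxabicyclo[4.1.0]heptan-3-yl 3-methylbutanoate | CC(C)CC(=O)O[C@@H]1C(=O)[C@@]2(C)O[C@H]2C[C@H]1[C@]1(C(O)CC=C(C)C)CO1 | intermediate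
28 | (1S,3S,4R,6S)-1-methyl-4-[(2R)-2-(4-methylpent-3-enoyl)oxiran-2-yl]-2-oxo-7-oxabicyclo[4.1.0]heptan-3-yl 3-methylbutanoate | CC(C)CC(=O)O[C@@H]1C(=O)[C@@]2(C)O[C@H]2C[C@H]1[C@]1(C(=O)CC=C(C)C)CO1 | intermediate
29 | (1S,3S,4R,6S)-4-{(2R)-2-[(2E)-4-hydroperoxy-4-methylpent-2-enoyl]oxiran-2-yl}-1-methyl-2-oxo-7-oxabicyclo[4.1.0]heptan-3-yl 3-methylbutanoate | CC(C)CC(=O)O[C@@H]1C(=O)[C@@]2(C)O[C@H]2C[C@H]1[C@]1(C(=O)/C=C/C(C)(C)OO)CO1 | target

Total step count: 18. Longest linear sequence: 17 steps (steps 1–7, then 9–18); step 8 is a one-step branch.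

Steps most likely to fail

Step 9. The conjugate addition to C1, which sits next to the fully substituted C7, may be slow, and the domino may stall at the Michael adduct, which can rest as a cyclic hemiacetal (enol oxygen of the β-keto ester on C5) so that ring closure and dehydration do not follow. The fallback separates the two bond formations and removes the ester before ring closure. It sets out from 12 and 15: the Michael adduct 16 is isolated after the amine-catalysed addition at rt. Its allyl ester is then cleaved and decarboxylated (Pd(OAc)2, PPh3, HCO2H, Et3N, THF, rt) to give the keto aldehyde 5-oxo-3-[(2R)-2-{4-methyl-1-[(triethylsilyl)oxy]pent-3-en-1-yl}oxiran-2-yl]heptanal F1, which has no enolised β-keto ester to trap the aldehyde and cannot undergo retro-Michael loss of a stabilised enolate. A classical intramolecular aldol condensation of F1 (piperidinium acetate, toluene, 60 °C), in which only C4 can close a six-membered ring onto C5, returns to the route at enone 20.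

Step 18. Hydrogen abstraction by singlet oxygen may occur from the C11 methyl groups instead of C9, giving the secondary allylic hydroperoxide with an isopropenyl terminus. The fallback is ionic and fixes the regiochemistry. It sets out from diketone 28: Markovnikov bromohydroperoxidation of the C10=C11 alkene (N-bromosuccinimide, anhydrous H2O2 in Et2O, −40 °C) should give the β-bromo hydroperoxide (1S,3S,4R,6S)-4-[(2R)-2-(3-bromo-4-hydroperoxy-4-methylpentanoyl)oxiran-2-yl]-1-methyl-2-oxo-7-oxabicyclo[4.1.0]heptan-3-yl 3-methylbutanoate F2, with bromine on C10 and the hydroperoxide on the tertiary C11. Et3N (CH2Cl2, 0 °C) then removes HBr by E1cB elimination across C9–C10, the bromide being β to the C8 ketone, and returns to the route at target 29.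

Step 4. The allylic barium reagent may lose its α-regioselectivity (bond formation through the dimethyl-substituted terminus to give the 1,1-dimethylallyl carbinol) or attack the oxirane. The fallback builds the trisubstituted alkene after the addition. It sets out from aldehyde 4: allylmagnesium bromide (THF, −78 °C) gives the homoallylic alcohol 1-[(2S)-2-{[(4-methoxybenzyl)oxy]methyl}oxiran-2-yl]but-3-en-1-ol F3. Cross-metathesis of its terminal alkene with 2-methylbut-2-ene (second-generation Grubbs catalyst, CH2Cl2, 40 °C) returns to the route at alcohol 7.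

Further compounds
F1 | step 9 | 5-oxo-3-[(2R)-2-{4-methyl-1-[(triethylsilyl)oxy]pent-3-en-1-yl}oxiran-2-yl]heptanal (C3 configured as C1 of the target) | O=CC[C@H](CC(=O)CC)[C@]1(C(O[Si](CC)(CC)CC)CC=C(C)C)CO1
F2 | step 18 | (1S,3S,4R,6S)-4-[(2R)-2-(3-bromo-4-hydroperoxy-4-methylpentanoyl)oxiran-2-yl]-1-methyl-2-oxo-7-oxabicyclo[4.1.0]heptan-3-yl 3-methylbutanoate (C10 unfixed) | CC(C)CC(=O)O[C@@H]1C(=O)[C@@]2(C)O[C@H]2C[C@H]1[C@]1(C(=O)CC(Br)C(C)(C)OO)CO1
F3 | step 4 | 1-[(2S)-2-{[(4-methoxybenzyl)oxy]methyl}oxiran-2-yl]but-3-en-1-ol (both C8 epimers) | COc1ccc(COC[C@]2(C(O)CC=C)CO2)cc1
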